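## Structural features

Auranetin (13) is a flavone: a benzene ring A fused along C4a–C8a to a 4-pyranone ring C, with a 4-methoxyphenyl ring B joined to C2 by a single bond. Ring A carries three adjacent methoxy groups on C6, C7 and C8 and one hydrogen on C5, so with O1 on C8a it is a 1,2,3,4-tetraoxygenated benzene with a single carbon substituent. Ring C carries a fourth methoxy group on C3 next to the C4 carbonyl, and ring B a fifth on C4'. The molecule is flat and achiral, so there are no stereocenters and no stereochemical relations to control. The target itself is robust, but several intermediates are not: an electron-rich, light-sensitive methoxyquinone, an acid-labile enol-ether allylic alcohol and an air-sensitive hydroquinone. The real difficulty is regiochemical: the C2–C3–C4 unit, already oxygenated at C3, must be attached at exactly one carbon of a ring A bearing four oxygens, and O1 must be distinguished from the other three. The oxygens on C8a and C6 are para, so ring A is the reduced form of 2,3-dimethoxy-1,4-benzoquinone, whose only two unsubstituted carbons are equivalent. One of these becomes C4a and the carbonyl oxygen next to it becomes O1, which is what step 7 exploits.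

## Logic of the disconnections

13 to 12. The O–CH3 bond on the C6 oxygen is cut. This oxygen is the one that ring C does not use, so it leaves the key step as a free phenol. Deferring its methylation costs one simple step and avoids any earlier differentiation of oxygens. The forward step only has to alkylate the single phenol of a molecule with no other acidic site.

12 to 4 and 10, through 11. Two bonds of ring C are cut, O1–C2 and C4–C4a. Cutting O1–C2 reveals 11, a phenol ortho to a β-methoxy enone. Cutting C4–C4a then separates an acyl unit at the aldehyde oxidation level (10) from ring A at the quinone oxidation level (4), and 4 plus 10 is isomeric with 11, so no external oxidant or reductant is needed. The gain is full convergence: 4 holds ring A with all four oxygens, and 10 holds C2, C3, C4, the C3 methoxy group and ring B. The demand is heavy: formyl hydrogen abstraction must beat every other photoreaction, the acyl radical must bond to carbon, and the ortho hydroxyl must displace methanol at a fully substituted β-carbon.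

4 to 3 to 1. The C4 carbonyl of 4 is traced back to an aryl methyl ether, and the phenol oxygen of 3 to the formyl carbon of 1, an aryl–carbon bond exchanged for an aryl–oxygen bond. This reaches 1, which is commercial and already has the three contiguous methoxy groups. The forward steps must stop at the para-quinone and must not cleave the other two ethers.

10 to 9 to 8. No skeletal bond is cut; C4 is returned from the aldehyde to the ester level. The ester is what the carbon–carbon assembly delivers, and full reduction followed by selective allylic oxidation is more dependable than a partial reduction of a vinylogous carbonate. The demand is that 9 is handled without acid.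

8 to 7. The enol O–CH3 bond on the future C2 is cut, revealing a β-keto ester. This methoxy group is the leaving group of step 7. The forward step must alkylate oxygen and not carbon.

7 to 5 and 6. The bond between the α-carbon and the ketone carbon, the future C3–C2 bond, is cut. This gives two commercial esters: 5 supplies C4, C3 and the C3 methoxy group, and 6 supplies C2 and ring B. The forward step must favour the crossed condensation over self-condensation of 5.

## Other disconnections considered

Alternative 1: The cut is C4a–C8a inside ring A, with C4 carried as a masked aldehyde.
- Forward step: dimethyl squarate A1 would take up (E)-3,3-diethoxyprop-1-enyllithium at one carbonyl, and methylation of the tertiary alkoxide would give racemic cyclobutenone A2. Heating A2 in toluene or xylene should open the four-membered ring in a conrotatory 4π process, with the C4 methoxy group turning outward and the alkenyl group inward. A 6π electrocyclisation between the former carbonyl carbon and the alkene terminus, then enolisation, would give phenol A3.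
- In its favour: the reaction class is well established, needs no reagent, and places the phenol oxygen, the three methoxy groups and C4 on ring A without ambiguity. On certainty of the key step it is better than the chosen plan, and on regiocontrol of ring A it is its equal.
- Against it here: it builds only ring A, and a ring A of this pattern is available from commercial 1 through 3 in one or two steps. A3 is a protected salicylaldehyde, so C3, C2, ring B, the C3 methoxy group, the C4 ketone and ring C all remain to be made. That would add at least four or five steps to the two or three needed for A3.
- Comparison: the chosen plan forms both ring C bonds at the final oxidation level in one step, so it is ahead on convergence and step economy and behind on precedent.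

Alternative 2: The cut is C3–C4 of ring C.
- Forward step: racemic dialdehyde A4 would be treated with SmI2 (samarium diiodide, divalent samarium) in THF at low temperature. Electron transfer to a formyl group gives a ketyl that couples with the other carbonyl carbon and closes ring C as chromane-3,4-diol A5. The 3,4-cis relation would come from a samarium-bridged diolate and the 2,3-trans relation from ring B taking an equatorial position.
- In its favour: ketyl–carbonyl pinacol closures to six-membered cis-diols are known, mild chemistry, and the step installs the oxygens on C3 and C4 together. On precedent of the reaction type it is better than the chosen plan, and in closing one ring in one step it is its equal.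
- Against it here: A5 is four electrons below the flavone oxidation level, so oxidation at C4, dehydrogenation across C2–C3 and methylation of the C3 hydroxyl must follow. Three stereocenters are made only to be erased. The aliphatic aldehyde of A4 is α-aryl and α-aryloxy, so it enolises readily, and α-aryloxy carbonyl groups tend to lose the aryloxy group reductively under SmI2, which would cut the ether link before the ring closes. Making A4 also needs alkylation of a phenol flanked by two ortho substituents.
- Comparison: the sequence would be longer than eight steps, so the chosen plan is ahead on redox and step economy and behind on precedent.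

Alternative 3: Three bonds around C4 are cut at once: C4a–C4, C4–C3 and O1–C2.
- Forward step: iodophenol A6 (from 3 by iodination ortho to the hydroxyl), carbon monoxide A7 and 4-ethynylanisole A8 would be combined with PdCl2(PPh3)2 in Et2NH. Oxidative addition of zerovalent palladium into the C–I bond, CO insertion, coupling with the alkyne and amine-mediated 6-endo closure of the phenol oxygen should give flavone A9.
- In its favour: it is known, convergent chemistry from simple components, and A9 would be reached in three steps from 1, against seven steps to 12. On step count and precedent it is better than the chosen plan, and on regiocontrol of ring A it is its equal, provided iodination goes ortho to the hydroxyl.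
- Against it here: A9 has hydrogen on C3, so the C3 oxygen must be added afterwards by metalation and oxidation, or epoxidation and rearrangement, then methylation. This late oxidation of an electron-rich polymethoxyflavone is the least dependable part of that sequence. Closure in the 5-exo sense competes, and the step needs toxic CO under pressure.
- Comparison: even with two added steps it would take about five or six steps against eight, so it stays ahead on step economy. The chosen plan's advantages are that the C3 methoxy group comes from a commercial ester and that no late C–H oxidation, transition metal or CO is needed.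

Key step: step 7

Assumption: the enol ether geometry set in step 4 is taken as Z (the two vicinal methoxy groups cis, aryl cis to the carbonyl group), as drawn for 8 to 11. Ring closure in step 7 passes through a tetrahedral C2 and the enal can isomerise under light, so any E isomer should give the same 12 and is carried along unseparated.

## Route

Step 1
Reactants: 1 2,3,4-trimethoxybenzaldehyde
Product: 3 2,3,4-trimethoxyphenol, via aryl formate 2 (not isolated)
Conditions: 30% H2O2, H2SO4 (cat.), MeOH, rt
Reagents that add atoms: hydrogen peroxide, OO
Why: Acid-catalysed Dakin oxidation: hydrogen peroxide adds to the aldehyde, the electron-rich aryl group migrates to oxygen (Baeyer–Villiger-type shift) to give formate 2, and methanol cleaves 2 in the same flask.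

Step 2
Reactants: 3 2,3,4-trimethoxyphenol
Product: 4 2,3-dimethoxy-1,4-benzoquinone
Conditions: (NH4)2Ce(NO3)6 (2.2 equiv), MeCN–H2O, 0 °C
Reagents that add atoms: water, O
Why: Oxidative demethylation of a para-methoxyphenol: two one-electron oxidations by tetravalent cerium give a phenoxonium ion, water adds at the methoxy-bearing para carbon and methanol is lost; attack para to the hydroxyl is favoured over ortho, so the 1,4-quinone should form.

Step 3
Reactants: 5 methyl methoxyacetate; 6 methyl 4-methoxybenzoate
Product: 7 methyl 2-methoxy-3-(4-methoxyphenyl)-3-oxopropanoate (racemic, C2 configurationally labile)
Conditions: NaH (2.2 equiv), THF, reflux, slow addition of 5 to 6 (1.5 equiv); then AcOH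
Reagents that add atoms: none
Why: Crossed Claisen condensation: the enolate of 5, kept dilute by slow addition, is acylated by the non-enolisable ester 6 present in excess, and irreversible deprotonation of the doubly activated C–H of 7 drives the equilibrium.

Step 4
Reactants: 7 methyl 2-methoxy-3-(4-methoxyphenyl)-3-oxopropanoate
Product: 8 methyl (Z)-2,3-dimethoxy-3-(4-methoxyphenyl)prop-2-enoate
Conditions: Me2SO4, K2CO3, DMF, 0 °C to rt
Reagents that add atoms: dimethyl sulfate, COS(=O)(=O)OC
Why: O-Alkylation of an ambident β-keto ester enolate: a hard electrophile, a potassium counter-ion and a dipolar aprotic solvent direct methylation to oxygen, while C-methylation would have to build a quaternary carbon next to a methoxy group; the dissociated W-shaped enolate should give mainly the Z enol ether.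

Step 5
Reactants: 8 methyl (Z)-2,3-dimethoxy-3-(4-methoxyphenyl)prop-2-enoate
Product: 9 (Z)-2,3-dimethoxy-3-(4-methoxyphenyl)prop-2-en-1-ol
Conditions: iBu2AlH (2.5 equiv), CH2Cl2, −78 °C; aq. KNaC4H4O6
Reagents that add atoms: none
Why: 1,2-Reduction of an α,β-unsaturated ester with iBu2AlH to the allylic alcohol; the fully substituted, donor-bearing β-carbon should not accept hydride, and the tartrate work-up avoids the acid that would ionise the enol-ether allylic alcohol.

Step 6
Reactants: 9 (Z)-2,3-dimethoxy-3-(4-methoxyphenyl)prop-2-en-1-ol
Product: 10 (Z)-2,3-dimethoxy-3-(4-methoxyphenyl)prop-2-enal
Conditions: MnO2 (activated, excess), CH2Cl2, rt, dark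
Reagents that add atoms: none
Why: Allylic alcohol oxidation with MnO2, neutral and heterogeneous, should stop at the aldehyde and leave the enol ether untouched.

Step 7
Reactants: 4 2,3-dimethoxy-1,4-benzoquinone; 10 (Z)-2,3-dimethoxy-3-(4-methoxyphenyl)prop-2-enal
Product: 12 6-hydroxy-3,7,8-trimethoxy-2-(4-methoxyphenyl)chromen-4-one, via acylhydroquinone 11 (not isolated)
Conditions: 4 (2 equiv), hν (blue LEDs, 420–450 nm), PhCF3, Ar, rt; then TsOH·H2O (cat.), 60 °C
Reagents that add atoms: none
Why: Proposed new method: blue light excites only the n,π* band of quinone 4, whose triplet abstracts the formyl hydrogen of 10 (the β-methoxy donor stabilises the acylium character of that transition state); the nucleophilic σ-acyl radical, slow to lose CO because it is α,β-unsaturated, bonds to one of the two equivalent unsubstituted ring carbons, by recombination with the semiquinone at carbon or by addition to ground-state 4 and hydrogen return, and enolisation gives acylhydroquinone 11 with the new C4–C4a bond. The closest known reaction type is the photochemical acylation of 1,4-quinones with aldehydes, enals included, to acylhydroquinones, with closure to chromanones done separately; a one-flask closure onto a β-methoxy enone giving the chromone directly has not been shown. Ring C closes by 6-endo-trig oxa-Michael addition of the hydroxyl ortho to the acyl group to the β-carbon, then acid-assisted loss of methanol (addition–elimination, as in the closure of o-hydroxyaryl β-alkoxy or β-amino enones to chromones), driven by formation of the aromatic 4-pyranone; this forms O1–C2. No stereocenter is formed, and the alkene geometry of 10 is lost in the tetrahedral adduct. The selectivity needed is C-acylation over O-acylation, [2+2] photocycloaddition and electron transfer; the weak formyl C–H bond, the tetrasubstituted push–pull alkene (a poor cycloaddition partner), the nonpolar solvent and the exclusion of oxygen favour the acyl radical path. Regiochemistry needs no control, because 4 is symmetric, its methoxy-bearing carbons are blocked, and only the ortho hydroxyl can reach C2 through a six-membered transition state, which leaves the para hydroxyl as the C6 phenol. Product 12 is no longer a hydroquinone and absorbs below the irradiation wavelength, so it should tolerate excess 4 and the light.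

Step 8
Reactants: 12 6-hydroxy-3,7,8-trimethoxy-2-(4-methoxyphenyl)chromen-4-one
Product: 13 Auranetin, 3,6,7,8-tetramethoxy-2-(4-methoxyphenyl)chromen-4-one
Conditions: MeI, K2CO3, acetone, reflux
Reagents that add atoms: iodomethane, CI
Why: Williamson ether synthesis on the only acidic group; the C6 hydroxyl is not hydrogen-bonded to the C4 carbonyl and should alkylate readily.

## Compound list

1 | 2,3,4-trimethoxybenzaldehyde | COc1ccc(C=O)c(OC)c1OC | starting material
2 | 2,3,4-trimethoxyphenyl formate | COc1ccc(OC=O)c(OC)c1OC | intermediate
3 | 2,3,4-trimethoxyphenol | COc1ccc(O)c(OC)c1OC | intermediate
4 | 2,3-dimethoxy-1,4-benzoquinone | COC1=C(OC)C(=O)C=CC1=O | intermediate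
5 | methyl methoxyacetate | COCC(=O)OC | starting material
6 | methyl 4-methoxybenzoate | COC(=O)c1ccc(OC)cc1 | starting material
7 | methyl 2-methoxy-3-(4-methoxyphenyl)-3-oxopropanoate (racemic) | COC(=O)C(OC)C(=O)c1ccc(OC)cc1 | intermediate
8 | methyl (Z)-2,3-dimethoxy-3-(4-methoxyphenyl)prop-2-enoate | COc1ccc(/C(OC)=C(/OC)C(=O)OC)cc1 | intermediate
9 | (Z)-2,3-dimethoxy-3-(4-methoxyphenyl)prop-2-en-1-ol | COc1ccc(/C(OC)=C(/OC)CO)cc1 | intermediate
10 | (Z)-2,3-dimethoxy-3-(4-methoxyphenyl)prop-2-enal | COc1ccc(/C(OC)=C(/OC)C=O)cc1 | intermediate
11 | (Z)-1-(2,5-dihydroxy-3,4-dimethoxyphenyl)-2,3-dimethoxy-3-(4-methoxyphenyl)prop-2-en-1-one | COc1ccc(/C(OC)=C(/OC)C(=O)c2cc(O)c(OC)c(OC)c2O)cc1 | intermediate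
12 | 6-hydroxy-3,7,8-trimethoxy-2-(4-methoxyphenyl)chromen-4-one | COc1ccc(-c2oc3c(OC)c(OC)c(O)cc3c(=O)c2OC)cc1 | intermediate
13 | Auranetin, 3,6,7,8-tetramethoxy-2-(4-methoxyphenyl)chromen-4-one | COc1ccc(-c2oc3c(OC)c(OC)c(OC)cc3c(=O)c2OC)cc1 | target

## Step count and least certain steps

Total: 8 steps. Longest linear sequence: 6 steps (steps 3 to 8, from 5 and 6 to 13). The quinone arm is 2 steps (1 to 4) before the union in step 7.

Step 7 (key step, proposed new method).
- What may go wrong: the excited quinone may be consumed by paths other than formyl hydrogen abstraction. These are electron transfer from, energy transfer to, or [2+2] cycloaddition with the anisyl enol ether, and bonding of the radical pair at oxygen. The cause is that the methoxy donors weaken the hydrogen-abstracting power of the quinone triplet, and the enal carries an oxidisable, isomerisable π system. Quenching of the triplet by the phenolic hydroxyls of 11 and 12 as they build up would also lower conversion and could photo-oxidise 11 before it closes.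
- Fallback (known chemistry, sets out from 3 and comes back at 13): 3 would be acylated ortho to its hydroxyl with methoxyacetic acid in BF3·OEt2 at about 85 °C, through the aryl ester and a boron-chelated Fries-type shift, to give 1-(2-hydroxy-3,4,5-trimethoxyphenyl)-2-methoxyethanone F1. Esterification with 4-methoxybenzoyl chloride in pyridine should give 6-(2-methoxyacetyl)-2,3,4-trimethoxyphenyl 4-methoxybenzoate F2. Baker–Venkataraman rearrangement (KOH, pyridine, 50 °C, then aqueous AcOH) should move the aroyl group to carbon and give 1-(2-hydroxy-3,4,5-trimethoxyphenyl)-2-methoxy-3-(4-methoxyphenyl)propane-1,3-dione F3. Cyclodehydration (H2SO4 cat., AcOH, 100 °C) would close ring C and give 13 directly, so steps 2 to 8 would not be needed.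

Step 4.
- What may go wrong: methylation at the doubly activated carbon may compete with methylation at oxygen, and a mixture of geometric isomers may form, because the enolate is ambident and the α-methoxy group only partly shields carbon.
- Fallback (sets out from 7 and comes back at 8): acetalisation and elimination in place of enolate alkylation. 7 with trimethyl orthoformate and catalytic H2SO4 in MeOH should give methyl 2,3,3-trimethoxy-3-(4-methoxyphenyl)propanoate F4. Heating F4 with catalytic TsOH in toluene, with removal of methanol, should eliminate to 8. Carbon alkylation is excluded by this mechanism.

Step 5.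
- What may go wrong: over-reduction or conjugate hydride delivery, and above all acid-triggered ionisation of the allylic hydroxyl during work-up or chromatography, because the two enol-ether oxygens stabilise the allyl cation.
- Fallback (sets out from 8 and comes back at 10, passing over 9 and step 6): 8 with MeNH(OMe)·HCl and iPrMgCl in THF at −20 °C should give (Z)-N,2,3-trimethoxy-N-methyl-3-(4-methoxyphenyl)prop-2-enamide F5. Reduction of F5 with iBu2AlH at −78 °C should stop at a chelated tetrahedral adduct and release 10 on work-up.

Step 3.
- What may go wrong: self-condensation of the enolate of 5 may outrun acylation, because the electron-rich ester 6 is a sluggish acceptor.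
- Fallback (sets out from 5 and comes back at 7): aldol addition and oxidation in place of the Claisen condensation. The lithium enolate of 5 (LiN(iPr)2, THF, −78 °C) should add irreversibly to 4-methoxybenzaldehyde and give, after aqueous NH4Cl, methyl 3-hydroxy-2-methoxy-3-(4-methoxyphenyl)propanoate F6 as a mixture of diastereomers. Oxidation of the benzylic alcohol of F6 with MnO2 in CH2Cl2 should give 7.

## Further compounds

F1 | step 7 | 1-(2-hydroxy-3,4,5-trimethoxyphenyl)-2-methoxyethanone | COCC(=O)c1cc(OC)c(OC)c(OC)c1O
F2 | step 7 | 6-(2-methoxyacetyl)-2,3,4-trimethoxyphenyl 4-methoxybenzoate | COCC(=O)c1cc(OC)c(OC)c(OC)c1OC(=O)c1ccc(OC)cc1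
F3 | step 7 | 1-(2-hydroxy-3,4,5-trimethoxyphenyl)-2-methoxy-3-(4-methoxyphenyl)propane-1,3-dione (racemic) | COC(C(=O)c1ccc(OC)cc1)C(=O)c1cc(OC)c(OC)c(OC)c1O
F4 | step 4 | methyl 2,3,3-trimethoxy-3-(4-methoxyphenyl)propanoate (racemic) | COC(=O)C(OC)C(OC)(OC)c1ccc(OC)cc1
F5 | step 5 | (Z)-N,2,3-trimethoxy-N-methyl-3-(4-methoxyphenyl)prop-2-enamide | COc1ccc(/C(OC)=C(/OC)C(=O)N(C)OC)cc1
F6 | step 3 | methyl 3-hydroxy-2-methoxy-3-(4-methoxyphenyl)propanoate (mixture of racemic diastereomers) | COC(=O)C(OC)C(O)c1ccc(OC)cc1
A1 | alternative 1 | dimethyl squarate, 3,4-dimethoxycyclobut-3-ene-1,2-dione | COC1=C(OC)C(=O)C1=O
A2 | alternative 1 | (E)-4-(3,3-diethoxyprop-1-en-1-yl)-2,3,4-trimethoxycyclobut-2-en-1-one (racemic) | CCOC(OCC)/C=C/C1(OC)C(OC)=C(OC)C1=O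
A3 | alternative 1 | 6-(diethoxymethyl)-2,3,4-trimethoxyphenol | CCOC(OCC)c1cc(OC)c(OC)c(OC)c1O
A4 | alternative 2 | 3,4,5-trimethoxy-2-[1-(4-methoxyphenyl)-2-oxoethoxy]benzaldehyde (racemic) | COc1ccc(C(C=O)Oc2c(OC)c(OC)c(OC)cc2C=O)cc1
A5 | alternative 2 | racemic 2,3-trans-3,4-cis-6,7,8-trimethoxy-2-(4-methoxyphenyl)chromane-3,4-diol (one enantiomer drawn) | COc1ccc([C@@H]2Oc3c(OC)c(OC)c(OC)cc3[C@@H](O)[C@H]2O)cc1
A6 | alternative 3 | 6-iodo-2,3,4-trimethoxyphenol | COc1cc(I)c(O)c(OC)c1OC
A7 | alternative 3 | carbon monoxide | [C-]#[O+]
A8 | alternative 3 | 4-ethynylanisole, 1-ethynyl-4-methoxybenzene | C#Cc1ccc(OC)cc1
A9 | alternative 3 | 6,7,8-trimethoxy-2-(4-methoxyphenyl)chromen-4-one | COc1ccc(-c2cc(=O)c3cc(OC)c(OC)c(OC)c3o2)cc1
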